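## Structural features

The target is a 5,6,7,8-tetrahydro-1H-isochromen-8-one: a 2H-pyran (O2, C1, C8a, C4a, C4, C3) fused through the C4a=C8a bond to a cyclohexenone (C4a, C5, C6, C7, C8, C8a), with an (E)-propenyl group on C3. O2, the diene C3=C4–C4a=C8a and the C8 carbonyl form a doubly vinylogous ester, and the ring fusion is what keeps the 2H-pyran closed. The only stereocentres, C6 (secondary alcohol, R) and C7 (quaternary, methyl and acyloxy, R), are adjacent and lie between C5 and the C8 ketone, with their oxygens cis on the carbocycle. C7 carries the ester of 4-hydroxy-2-methoxy-6-methylbenzoic acid, a di-ortho-substituted benzoate whose carbonyl is shielded. That shielding makes the ester hard to form by acylating a tertiary alcohol, but also slow to migrate to O6 or to be attacked by enolates. Fragile points are the free C6 hydroxyl, which is β to the C8 ketone across a quaternary carbon (retro-aldol and acyl shift under base), the acid- and oxidant-sensitive dienol ether, the alkenes that rule out hydrogenolysis, and the phenol. The real difficulty is the quaternary C7–O stereocentre with its hindered ester next to C6, and closing both rings without disturbing it. The key step exploits the fact that C8a is the central carbon of a 1,3-dicarbonyl (C8 ketone, C1 carboxyl) while C4a, C4, C3 and O2 are a masked ynone, so one acyclic chain can bond C8a to C4a and O2 to C1 and deliver the C1-oxo (2-pyranone) form of the bicycle.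

## Logic of the disconnections

23 to 22: the two O–Si bonds (at O6 and at the phenol) are cut last. The free C6 hydroxyl and the phenol are the groups that invite retro-aldol opening, acyl shift and acylation, so every earlier step runs without an acidic OH. The forward step must use near-neutral fluoride.

22 to 20 to 19: the two C1–H bonds are traded for the C1 carbonyl. This turns the pyran into an aromatic 2-pyranone whose O2–C1 bond can be made by acylating an enol oxygen, and makes C1 an ester carbon. The forward steps must place hydride on C1 and not on the C8 ketone, and the second hydride must enter cation 21 at C1.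

19 to 17 (key): C4a–C8a and O2–C1 are cut, which opens both rings at once. The bicycle becomes an acyclic chain that holds only the two stereocentres. The forward step must attack through carbon in a 6-exo-dig sense, must outrun propargyl–allenyl isomerisation at C5, must reach the Z enone for lactonisation, and must spare both silyl ethers and the C7 ester.

17 to 15 and 16: the C3–C4 acyl–alkynyl bond is cut, so that the ynone, the most sensitive function, appears only one step before it is used. This leaves a terminal alkyne and a commercial acid chloride. The coupling must tolerate the acidic C8a methylene.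

15 to 13 and 14: the C8–C8a bond is cut (β-keto ester to ester plus acetate enolate). C8 then is a plain methyl ester during the stereochemical steps. The enolate must attack a hindered ester and leave the aroyl ester alone.

13 to 12 to 10 and 11: the O6–Si bond and then the C5–C6 bond are cut. Adding a propargyl metal to the C6 aldehyde brings in C5, C4a and C4 and sets C6 relative to C7. The problem falls to an aldehyde with one stereocentre. The forward step must control the aldehyde face and must not trigger an O7 to O6 acyl shift.

10 to 9 and 6: the C7–O bond is cut, not the acyl C–O bond. Acylating a tertiary alcohol with a di-ortho-substituted acid is the worst way to make this ester. Attack of an enamine carbon on a peroxide oxygen avoids it and sets the quaternary centre with a catalyst. The forward step needs high facial selectivity and a peroxide that still transfers oxygen.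

9 to 7 and 8: the C6–C7 bond is cut (formylation of a propanoate), which leaves two bulk esters. The forward step must keep the formyl ester as its enolate until work-up so that it does not condense with itself.

6 to 5 and 4, then 5 to 4: one acyl–O bond of the diacyl peroxide is cut to give a peroxy acid and a carboxylic acid, and the O–OH bond of the peroxy acid is then cut back to the same acid and hydrogen peroxide. Both halves of the symmetrical peroxide thus come from one arene building block, two molecules of it for each molecule of peroxide. The forward steps must activate a shielded carboxyl group under neutral conditions and keep the peroxy compounds cold and in solution.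

4 to 3 to 2 to 1: the acid oxidation level, the O–CH3 bond and the O–Si bond are cut in turn. 1 is commercial and carries both phenols. The unchelated 4-hydroxyl reacts first, so it must be silylated before the 2-hydroxyl is methylated, and every step must be mild to an aryl silyl ether.

## Other disconnections considered

Alternative 1: The cut is the C7–C8 bond of the carbocycle. In the forward step a chiral triazolium-derived carbene turns the C8 aldehyde of the monocyclic pyran keto aldehyde A2 into an acyl-anion equivalent, which adds to the C7 methyl ketone and gives the bicyclic tertiary α-ketol A1.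
- In its favour: the quaternary C7 centre is created in the ring-forming step under catalyst control, whereas the chosen key step creates no stereocentre. The pyran already has C1 at its final oxidation level, so no late hydride adjustment is needed. On that point the alternative is the better plan.
- Against it here: the aldehyde of A2 is the carbonyl of a vinylogous formate and a poor electrophile for carbene addition. The C6 silyloxy centre of A2 is α to the ketone and can epimerise under the basic conditions. A2 is a 2H-pyran without ring fusion and is expected to be prone to electrocyclic ring opening. A1 must still be esterified at a tertiary α-keto hydroxyl with the hindered acid 4, late, on a substrate open to retro-benzoin and α-ketol shifts.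
- Comparison: on structure both plans close the carbocycle, but the chosen plan closes both rings at once and carries the hindered ester from the start as a robust protecting group. On mechanism the two are about equal in precedent. On step count the alternative saves the two reductions at C1 but spends them on a separate pyran synthesis and the late acylation, so it is at best equal.

Alternative 2: The cuts are C5–C6 and C8–C8a. In the forward step the dianion of methyl acetoacetate A4 adds through its terminal carbon to the C6 aldehyde of 10, the same aldehyde the chosen route uses. Its central carbon then closes on the C8 methyl ester in a Dieckmann step and gives the enolised 2-methoxycarbonyl cyclohexane-1,3-dione A3.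
- In its favour: two C–C bonds and the carbocycle come from a cheap four-carbon unit in one operation. In speed and convergence to the carbocycle it is the better plan.
- Against it here: C6 would be set by a hard dianion under substrate control. The C6 alkoxide can lactonise onto the acetoacetate ester (a six-membered O-acylation) in competition with C-acylation at the hindered C8 ester, and it sits next to the C7 ester under strongly basic conditions. A3 can dehydrate across C5–C6. After A3 the pyran is still missing: the C4a oxygen must be exchanged for the C4–C3 unit by enol sulfonylation and cross-coupling, with C4a against C8 regiochemistry to control.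
- Comparison: C1 must again be reduced next to the C8 ketone, so on that chemoselectivity problem the two plans are equal. Both rely on classical enolate chemistry. The alternative needs clearly more steps after its key step and builds one ring where the chosen step builds two.

Alternative 3: The cut removes the benzoate ring at the two arene C–C bonds that flank the ester-bearing carbon. In the forward step the C7 but-2-ynoate A5 of the finished bicycle and the electron-rich diene A6 undergo a thermal Diels–Alder reaction. The terminal CH2 of A6 bonds to the methyl-bearing alkyne carbon and the ketene acetal carbon to the carboxyl-bearing one. Aromatisation by elimination gives the C6 silyl ether A7 with the 2-methoxy-4-hydroxy-6-methyl pattern directly.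
- In its favour: it avoids both the hindered acylation and the aroyl peroxide, needs no phenol protecting group and no differentiation of two phenols, and builds the arene in one step where the chosen route needs five to reach 6. On arene step economy it is the better plan.
- Against it here: the cycloaddition needs heat on the complete, sensitive core. The core's own dienes (C3=C4–C4a=C8a and the propenyl diene) can compete as 4π partners for the ynoate, and the nucleophilic diene can add to the C8 ketone or the dienone. The riskiest step comes last. An unhindered ynoate on C7 could not have passed through a base-mediated ring closure (it is a Michael acceptor, and the C8a enolate can attack its carbonyl), so C7 would need another protecting group and an extra deprotection and acylation.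
- Comparison: on mechanism the regiochemistry of the annulation is as dependable as that of the chosen key step. On structure the chosen plan uses the shielded benzoate as an asset. The gain in arene steps is offset by the exchange at C7, so the totals are about equal.

Key step: step 12

Remarks before the steps:
- Atom labels C1 to C8a follow the isochromene numbering of the target throughout.
- The chain of 17 and the bicycle of 19 map onto the target atom for atom (chain length, (E)-propenyl, benzoate pattern, 6R,7R).
- C1 of 19 is the lactone carbonyl carbon. It is not conjugated to the C8 ketone, and the ketone is intrinsically the better hydride acceptor. Selectivity for C1 must therefore come from the Lewis basicity of the pyranone oxygen and from shielding of C8 (step 13), and a fallback is given.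
- The phenol is carried as a triisopropylsilyl ether. A tert-butyldimethylsilyl ether of a phenol para to an ester would be lost to carbonate in the presence of the methanol that the lactonisation releases, and to the methoxide of the Claisen step. Sieves take up the methanol, and the last step uses buffered fluoride.
- The arene unit is made from aldehyde 1, because a di-ortho-substituted methyl benzoate cannot be saponified without losing an aryl silyl ether.
- Peroxide 6 takes two molecules of acid 4 for each molecule of hydrogen peroxide. It is assembled in two operations, perhydrolysis of 4 to peroxy acid 5 and carbodiimide coupling of 5 with a second molecule of 4, so that the active oxygen can be titrated before the second portion of 4 is committed.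
- Assumption: the enantiomer of the amine catalyst in step 7 is the one that delivers the (R) configuration at C7; both enantiomers are accessible from the two tert-leucines.

## Route

Step 1
Reactants: 1 2,4-dihydroxy-6-methylbenzaldehyde
Product: 2 2-hydroxy-6-methyl-4-(triisopropylsilyloxy)benzaldehyde
Conditions: TIPSCl (1.05 equiv), imidazole, CH2Cl2, 0 °C to rt
Reagents that add atoms: triisopropylsilyl chloride, CC(C)[Si](Cl)(C(C)C)C(C)C
Why: The 2-hydroxyl is tied in a hydrogen bond to the formyl group and is much less nucleophilic, so silyl ether formation should occur at O4 only.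

Step 2
Reactants: 2 2-hydroxy-6-methyl-4-(triisopropylsilyloxy)benzaldehyde
Product: 3 2-methoxy-6-methyl-4-(triisopropylsilyloxy)benzaldehyde
Conditions: MeOH, PPh3, DIAD, THF, 0 °C to rt
Reagents that add atoms: methanol, CO
Why: Mitsunobu etherification alkylates the acidic chelated phenol under neutral conditions that do not endanger the aryl silyl ether; with O4 already blocked only the 2-methoxy isomer can form.

Step 3
Reactants: 3 2-methoxy-6-methyl-4-(triisopropylsilyloxy)benzaldehyde
Product: 4 2-methoxy-6-methyl-4-(triisopropylsilyloxy)benzoic acid
Conditions: NaClO2, NaH2PO4, 2-methylbut-2-ene, tBuOH/H2O, 0 °C to rt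
Reagents that add atoms: sodium chlorite, [Na+].[O-]Cl=O
Why: Pinnick oxidation converts hindered, electron-rich benzaldehydes to acids at weakly acidic pH, which the silyl ether tolerates; the alkene traps hypochlorous acid so the ring is not chlorinated.

Step 4
Reactants: 4 2-methoxy-6-methyl-4-(triisopropylsilyloxy)benzoic acid
Product: 5 2-methoxy-6-methyl-4-(triisopropylsilyloxy)peroxybenzoic acid
Conditions: DCC (1.1 equiv), urea–hydrogen peroxide (5 equiv), THF/CH2Cl2, −10 to 0 °C; filtered, washed with cold water, dried, titrated iodometrically and kept as a cold solution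
Reagents that add atoms: hydrogen peroxide (as its urea adduct), OO
Why: Carbodiimide-mediated perhydrolysis: DCC takes up the acid through its unhindered carboxylate oxygen, and hydrogen peroxide, a small α-effect nucleophile used in excess, attacks the activated acyl carbon to give the peroxy acid under neutral, anhydrous conditions that the aryl silyl ether tolerates. Any 6 formed already at this stage is the product of step 5 and does no harm.

Step 5
Reactants: 5 2-methoxy-6-methyl-4-(triisopropylsilyloxy)peroxybenzoic acid; 4 2-methoxy-6-methyl-4-(triisopropylsilyloxy)benzoic acid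
Product: 6 bis[2-methoxy-6-methyl-4-(triisopropylsilyloxy)benzoyl] peroxide
Conditions: DCC (1.05 equiv), CH2Cl2, −10 to 0 °C; filtered and kept as a cold solution
Reagents that add atoms: none
Why: Carbodiimide coupling of a peroxy acid with a carboxylic acid, the standard synthesis of diacyl peroxides: the activated form of a second molecule of 4 is attacked by the terminal oxygen of 5, which closes the acyl–O–O–acyl unit. The peroxide is filtered from the urea and never concentrated to dryness.

Step 6
Reactants: 7 methyl propanoate; 8 methyl formate
Product: 9 methyl 2-methyl-3-oxopropanoate (racemic, aldehyde and enol forms)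
Conditions: NaH, MeOH (cat.), Et2O, 0 °C to rt; then cold 1 M HCl
Reagents that add atoms: none
Why: Crossed Claisen formylation: methyl formate cannot enolise and is the most electrophilic ester present, and the product is removed from the equilibrium as its sodium enolate until acidification.

Step 7
Reactants: 9 methyl 2-methyl-3-oxopropanoate; 6 bis[2-methoxy-6-methyl-4-(triisopropylsilyloxy)benzoyl] peroxide
Product: 10 methyl (2R)-2-methyl-2-{[2-methoxy-6-methyl-4-(triisopropylsilyloxy)benzoyl]oxy}-3-oxopropanoate
Conditions: (S)-N1,N1-diethyl-3,3-dimethylbutane-1,2-diamine·TfOH (20 mol%), BHT (10 mol%), CHCl3, 0 °C to rt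
Reagents that add atoms: none
Why: Asymmetric α-acyloxylation of an α-branched 1,3-dicarbonyl aldehyde by primary-amine enamine catalysis: the hydrogen-bonded enamino ester attacks the peroxide O–O bond through carbon, and the protonated tertiary amine of the catalyst holds the peroxide on one enamine face, which sets C7. The C7–O bond is formed at oxygen, so the shielded acyl carbon is never attacked, and the expelled acid 4 is recovered for steps 4 and 5.

Step 8
Reactants: 10 methyl (2R)-2-methyl-2-{[2-methoxy-6-methyl-4-(triisopropylsilyloxy)benzoyl]oxy}-3-oxopropanoate; 11 propargyl bromide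
Product: 12 methyl (2R,3R)-3-hydroxy-2-methyl-2-{[2-methoxy-6-methyl-4-(triisopropylsilyloxy)benzoyl]oxy}hex-5-ynoate
Conditions: Zn dust (activated), THF, 0 °C; then sat. aq. NH4Cl
Reagents that add atoms: none
Why: Barbier propargylation: allenylzinc bromide adds through its γ-carbon (SE2′) to give the homopropargylic alcohol. Zinc should chelate the aldehyde and the C8 ester carbonyl in a six-membered ring, and attack anti to the C7–O bond (past the methyl group) gives the 6R carbinol; the poorly donating acyloxy oxygen disfavours the competing five-membered chelate, and the shielded benzoate resists a shift to the new alkoxide.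

Step 9
Reactants: 12 methyl (2R,3R)-3-hydroxy-2-methyl-2-{[2-methoxy-6-methyl-4-(triisopropylsilyloxy)benzoyl]oxy}hex-5-ynoate
Product: 13 methyl (2R,3R)-3-(tert-butyldimethylsilyloxy)-2-methyl-2-{[2-methoxy-6-methyl-4-(triisopropylsilyloxy)benzoyl]oxy}hex-5-ynoate
Conditions: TBSOTf, 2,6-lutidine, CH2Cl2, −78 to 0 °C
Reagents that add atoms: tert-butyldimethylsilyl triflate, CC(C)(C)[Si](C)(C)OS(=O)(=O)C(F)(F)F
Why: Silyl triflate with a hindered pyridine base silylates secondary alcohols next to quaternary carbons without a basic alkoxide, so neither acyl shift nor retro-aldol can start.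

Step 10
Reactants: 13 methyl (2R,3R)-3-(tert-butyldimethylsilyloxy)-2-methyl-2-{[2-methoxy-6-methyl-4-(triisopropylsilyloxy)benzoyl]oxy}hex-5-ynoate; 14 methyl acetate
Product: 15 methyl (4R,5R)-5-(tert-butyldimethylsilyloxy)-4-methyl-4-{[2-methoxy-6-methyl-4-(triisopropylsilyloxy)benzoyl]oxy}-3-oxooct-7-ynoate
Conditions: LiN(iPr)2 (4.2 equiv), 14 (4 equiv), THF, −78 °C; then 13, −78 to −40 °C; AcOH at −78 °C
Reagents that add atoms: none
Why: Crossed Claisen condensation: 13 has no α-hydrogen and can only accept, its ester is activated by the α-oxygen, and the product is stored as its enolate. The di-ortho-substituted benzoate carbonyl is inert to the ester enolate and the triisopropylsilyl ether withstands the methoxide formed.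

Step 11
Reactants: 15 methyl (4R,5R)-5-(tert-butyldimethylsilyloxy)-4-methyl-4-{[2-methoxy-6-methyl-4-(triisopropylsilyloxy)benzoyl]oxy}-3-oxooct-7-ynoate; 16 (E)-crotonyl chloride
Product: 17 methyl (4R,5R,10E)-5-(tert-butyldimethylsilyloxy)-4-methyl-4-{[2-methoxy-6-methyl-4-(triisopropylsilyloxy)benzoyl]oxy}-3,9-dioxododec-10-en-7-ynoate
Conditions: PdCl2(PPh3)2 (2 mol%), CuI (4 mol%), Et3N (1.05 equiv), THF, rt
Reagents that add atoms: none
Why: Acyl Sonogashira coupling of a terminal alkyne with an acid chloride forms the C3–C4 bond directly at the ynone oxidation level. Only one equivalent of amine is used so that the β-keto ester is not acylated, and the E alkene of the acyl unit is retained.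

Step 12
Reactants: 17 methyl (4R,5R,10E)-5-(tert-butyldimethylsilyloxy)-4-methyl-4-{[2-methoxy-6-methyl-4-(triisopropylsilyloxy)benzoyl]oxy}-3,9-dioxododec-10-en-7-ynoate
Product: 19 (6R,7R)-6-(tert-butyldimethylsilyloxy)-7-methyl-1,8-dioxo-3-[(E)-prop-1-enyl]-5,6,7,8-tetrahydro-1H-isochromen-7-yl 2-methoxy-6-methyl-4-(triisopropylsilyloxy)benzoate, via exocyclic enone 18 (not isolated)
Conditions: Cs2CO3 (1.2 equiv), powdered 4 Å molecular sieves, MeCN (0.02 M), 0 °C to rt; aq. NH4Cl
Reagents that add atoms: none
Why: Cs2CO3 deprotonates C8a of the β-keto ester, and the soft, doubly stabilised carbanion adds to the ynone β-carbon C4a in a 6-exo-dig Michael addition that forms C4a–C8a and the carbocycle (C4a, C5, C6, C7, C8, C8a); protonation of the allenolate gives exocyclic enone 18. The E and Z forms of 18 equilibrate through the extended enolate, and in the Z form the oxygen on C3 attacks the C1 ester in a 6-exo-trig acyl substitution, expels methoxide and forms O2–C1 and the aromatic 2-pyranone, which is the thermodynamic sink. The closest known reactions are the base-mediated addition of β-keto esters to alkynones with lactonisation to 2-pyranones and the 6-exo-dig cyclisation of stabilised enolates onto alkynones; here both run in one chain. No stereocentre is created: C7 is quaternary and cannot epimerise, C6 is not α to a carbonyl, and C8a ends as an sp2 carbon. The step needs attack through carbon and not oxygen, which the softness of the β-keto ester carbanion toward a carbon electrophile secures. It needs cyclisation faster than propargyl–allenyl isomerisation at C5, which a weak heterogeneous base at 0 °C, high dilution and the gem-disubstitution at C7 that folds the chain should secure. Both silyl ethers must survive, which the triisopropylsilyl group on the phenol and the sieves that take up methanol secure. The shielded aroyl carbonyl cannot be attacked by the C8a enolate, as an unhindered ester on C7 would be.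

Step 13
Reactants: 19 (6R,7R)-6-(tert-butyldimethylsilyloxy)-7-methyl-1,8-dioxo-3-[(E)-prop-1-enyl]-5,6,7,8-tetrahydro-1H-isochromen-7-yl 2-methoxy-6-methyl-4-(triisopropylsilyloxy)benzoate
Product: 20 (6R,7R)-6-(tert-butyldimethylsilyloxy)-1-hydroxy-7-methyl-8-oxo-3-[(E)-prop-1-enyl]-5,6,7,8-tetrahydro-1H-isochromen-7-yl 2-methoxy-6-methyl-4-(triisopropylsilyloxy)benzoate (lactol, C1 epimers)
Conditions: iBu2AlH (1.1 equiv), CH2Cl2, −78 °C; MeOH, then aq. potassium sodium tartrate
Reagents that add atoms: none
Why: Partial reduction of a lactone to a lactol: iBu2AlH is an electrophilic hydride that binds the most Lewis-basic, least hindered carbonyl oxygen. The 2-pyranone oxygen (whose aluminium complex is an aromatic oxidopyrylium) is more basic than the C8 ketone oxygen, and C8 is flanked by the quaternary C7 with its bulky aroyloxy group. With one equivalent at −78 °C the reaction should stop at the lactol aluminate, which chelation to the C8 carbonyl also holds; the di-ortho-substituted benzoate is inert at this temperature.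

Step 14
Reactants: 20 (6R,7R)-6-(tert-butyldimethylsilyloxy)-1-hydroxy-7-methyl-8-oxo-3-[(E)-prop-1-enyl]-5,6,7,8-tetrahydro-1H-isochromen-7-yl 2-methoxy-6-methyl-4-(triisopropylsilyloxy)benzoate
Product: 22 (6R,7R)-6-(tert-butyldimethylsilyloxy)-7-methyl-8-oxo-3-[(E)-prop-1-enyl]-5,6,7,8-tetrahydro-1H-isochromen-7-yl 2-methoxy-6-methyl-4-(triisopropylsilyloxy)benzoate, via pyrylium ion 21 (not isolated)
Conditions: Et3SiH (3 equiv), BF3·OEt2 (1.5 equiv), CH2Cl2, −78 to −40 °C; sat. aq. NaHCO3
Reagents that add atoms: none
Why: Ionic reduction of a lactol to a cyclic ether, as in the conversion of coumarins to 2H-chromenes: BF3·OEt2 ionises the lactol (or its ring-opened tautomer, which recloses) to the aromatic pyrylium ion 21. Et3SiH then delivers hydride to the unsubstituted α-carbon C1, the least hindered position and the one that gives the stabilised doubly vinylogous ester, which as a neutral push-pull system should not be reduced further at low temperature.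

Step 15
Reactants: 22 (6R,7R)-6-(tert-butyldimethylsilyloxy)-7-methyl-8-oxo-3-[(E)-prop-1-enyl]-5,6,7,8-tetrahydro-1H-isochromen-7-yl 2-methoxy-6-methyl-4-(triisopropylsilyloxy)benzoate
Product: 23 (6R,7R)-6-hydroxy-7-methyl-8-oxo-3-[(E)-prop-1-enyl]-5,6,7,8-tetrahydro-1H-isochromen-7-yl 4-hydroxy-2-methoxy-6-methylbenzoate (CNP0187389.2)
Conditions: TBAF (4 equiv), AcOH (4 equiv), THF, 0 °C to rt
Reagents that add atoms: none
Why: Fluoride-mediated desilylation: buffered fluoride should remove the aryl silyl ether quickly and the hindered secondary silyl ether more slowly. The acetic acid keeps the medium near neutral, so neither retro-aldol opening of the β-hydroxy ketone nor an O7 to O6 acyl shift is triggered.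

## Compound list

1 | 2,4-dihydroxy-6-methylbenzaldehyde | O=Cc1c(C)cc(O)cc1O | starting material
2 | 2-hydroxy-6-methyl-4-(triisopropylsilyloxy)benzaldehyde | O=Cc1c(C)cc(O[Si](C(C)C)(C(C)C)C(C)C)cc1O | intermediate
3 | 2-methoxy-6-methyl-4-(triisopropylsilyloxy)benzaldehyde | O=Cc1c(C)cc(O[Si](C(C)C)(C(C)C)C(C)C)cc1OC | intermediate
4 | 2-methoxy-6-methyl-4-(triisopropylsilyloxy)benzoic acid | OC(=O)c1c(C)cc(O[Si](C(C)C)(C(C)C)C(C)C)cc1OC | intermediate
5 | 2-methoxy-6-methyl-4-(triisopropylsilyloxy)peroxybenzoic acid | OOC(=O)c1c(C)cc(O[Si](C(C)C)(C(C)C)C(C)C)cc1OC | intermediate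
6 | bis[2-methoxy-6-methyl-4-(triisopropylsilyloxy)benzoyl] peroxide | COc1cc(O[Si](C(C)C)(C(C)C)C(C)C)cc(C)c1C(=O)OOC(=O)c1c(C)cc(O[Si](C(C)C)(C(C)C)C(C)C)cc1OC | intermediate
7 | methyl propanoate | CCC(=O)OC | starting material
8 | methyl formate | COC=O | starting material
9 | methyl 2-methyl-3-oxopropanoate (racemic) | COC(=O)C(C)C=O | intermediate
10 | methyl (2R)-2-methyl-2-{[2-methoxy-6-methyl-4-(triisopropylsilyloxy)benzoyl]oxy}-3-oxopropanoate | COC(=O)[C@](C)(OC(=O)c1c(C)cc(O[Si](C(C)C)(C(C)C)C(C)C)cc1OC)C=O | intermediate
11 | propargyl bromide | C#CCBr | starting material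
12 | methyl (2R,3R)-3-hydroxy-2-methyl-2-{[2-methoxy-6-methyl-4-(triisopropylsilyloxy)benzoyl]oxy}hex-5-ynoate | COC(=O)[C@](C)(OC(=O)c1c(C)cc(O[Si](C(C)C)(C(C)C)C(C)C)cc1OC)[C@H](O)CC#C | intermediate
13 | methyl (2R,3R)-3-(tert-butyldimethylsilyloxy)-2-methyl-2-{[2-methoxy-6-methyl-4-(triisopropylsilyloxy)benzoyl]oxy}hex-5-ynoate | COC(=O)[C@](C)(OC(=O)c1c(C)cc(O[Si](C(C)C)(C(C)C)C(C)C)cc1OC)[C@H](O[Si](C)(C)C(C)(C)C)CC#C | intermediate
14 | methyl acetate | CC(=O)OC | starting material
15 | methyl (4R,5R)-5-(tert-butyldimethylsilyloxy)-4-methyl-4-{[2-methoxy-6-methyl-4-(triisopropylsilyloxy)benzoyl]oxy}-3-oxooct-7-ynoate | COC(=O)CC(=O)[C@](C)(OC(=O)c1c(C)cc(O[Si](C(C)C)(C(C)C)C(C)C)cc1OC)[C@H](O[Si](C)(C)C(C)(C)C)CC#C | intermediate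
16 | (E)-crotonyl chloride | C/C=C/C(Cl)=O | starting material
17 | methyl (4R,5R,10E)-5-(tert-butyldimethylsilyloxy)-4-methyl-4-{[2-methoxy-6-methyl-4-(triisopropylsilyloxy)benzoyl]oxy}-3,9-dioxododec-10-en-7-ynoate | C/C=C/C(=O)C#CC[C@@H](O[Si](C)(C)C(C)(C)C)[C@@](C)(OC(=O)c1c(C)cc(O[Si](C(C)C)(C(C)C)C(C)C)cc1OC)C(=O)CC(=O)OC | intermediate
18 | methyl (3R,4R,6Z)-4-(tert-butyldimethylsilyloxy)-3-methyl-3-{[2-methoxy-6-methyl-4-(triisopropylsilyloxy)benzoyl]oxy}-2-oxo-6-[(3E)-2-oxopent-3-enylidene]cyclohexane-1-carboxylate (not isolated) | C/C=C/C(=O)/C=C1/C[C@@H](O[Si](C)(C)C(C)(C)C)[C@@](C)(OC(=O)c2c(C)cc(O[Si](C(C)C)(C(C)C)C(C)C)cc2OC)C(=O)C1C(=O)OC | intermediate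
19 | (6R,7R)-6-(tert-butyldimethylsilyloxy)-7-methyl-1,8-dioxo-3-[(E)-prop-1-enyl]-5,6,7,8-tetrahydro-1H-isochromen-7-yl 2-methoxy-6-methyl-4-(triisopropylsilyloxy)benzoate | C/C=C/C1=CC2=C(C(=O)O1)C(=O)[C@](C)(OC(=O)c3c(C)cc(O[Si](C(C)C)(C(C)C)C(C)C)cc3OC)[C@H](O[Si](C)(C)C(C)(C)C)C2 | intermediate
20 | (6R,7R)-6-(tert-butyldimethylsilyloxy)-1-hydroxy-7-methyl-8-oxo-3-[(E)-prop-1-enyl]-5,6,7,8-tetrahydro-1H-isochromen-7-yl 2-methoxy-6-methyl-4-(triisopropylsilyloxy)benzoate (C1 epimers) | C/C=C/C1=CC2=C(C(O)O1)C(=O)[C@](C)(OC(=O)c3c(C)cc(O[Si](C(C)C)(C(C)C)C(C)C)cc3OC)[C@H](O[Si](C)(C)C(C)(C)C)C2 | intermediate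
21 | (6R,7R)-6-(tert-butyldimethylsilyloxy)-7-methyl-7-{[2-methoxy-6-methyl-4-(triisopropylsilyloxy)benzoyl]oxy}-8-oxo-3-[(E)-prop-1-enyl]-5,6,7,8-tetrahydroisochromenylium hydroxytrifluoroborate (not isolated) | C/C=C/c1cc2c(c[o+]1)C(=O)[C@](C)(OC(=O)c3c(C)cc(O[Si](C(C)C)(C(C)C)C(C)C)cc3OC)[C@H](O[Si](C)(C)C(C)(C)C)C2.O[B-](F)(F)F | intermediate
22 | (6R,7R)-6-(tert-butyldimethylsilyloxy)-7-methyl-8-oxo-3-[(E)-prop-1-enyl]-5,6,7,8-tetrahydro-1H-isochromen-7-yl 2-methoxy-6-methyl-4-(triisopropylsilyloxy)benzoate | C/C=C/C1=CC2=C(CO1)C(=O)[C@](C)(OC(=O)c3c(C)cc(O[Si](C(C)C)(C(C)C)C(C)C)cc3OC)[C@H](O[Si](C)(C)C(C)(C)C)C2 | intermediate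
23 | (6R,7R)-6-hydroxy-7-methyl-8-oxo-3-[(E)-prop-1-enyl]-5,6,7,8-tetrahydro-1H-isochromen-7-yl 4-hydroxy-2-methoxy-6-methylbenzoate | C/C=C/C1=CC2=C(CO1)C(=O)[C@](C)(OC(=O)c1c(C)cc(O)cc1OC)[C@H](O)C2 | target

## Step count and least certain steps

Total step count: 15. Longest linear sequence: 14 steps (1 to 23 through steps 1 to 5 and 7 to 15); the branch from methyl propanoate 7 (step 6) joins at step 7.

Step 12 (key step). The most likely failure is base-induced isomerisation of the ynone toward the allenyl ketone through the C5 methylene, followed by loss of the C6 silyloxy group. The second is stalling at the E form of 18, so that lactonisation does not follow; both compete because the C5 hydrogens are propargylic to an electron-poor alkyne. Fallback (amine relay, from 17 back to 19): 17 is treated with pyrrolidine (1 equiv, CH2Cl2, 0 °C). Aza-Michael addition at C4a should consume the alkyne within minutes and give the pyrrolidine enaminone F1, which can no longer isomerise. Warming F1 with AcOH in toluene (about 70 °C) should let the enol of the β-keto ester add to the protonated enaminone at C4a (6-exo-trig) and expel pyrrolidine. The same C4a–C8a bond forms by addition–elimination, and the resulting 18 lactonises under the acidic conditions to 19.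

Step 13. The most likely failure is hydride delivery to the C8 ketone, alone or together with C1, because a ketone α to an acyloxy group is intrinsically a better hydride acceptor than a lactone; the result would be over-reduction. Fallback (electrophilic activation in place of hydride selectivity, from 19 back to 22): 19 is O-methylated with MeOTf and 2,6-di-tert-butyl-4-methylpyridine (CH2Cl2, 0 °C). Methylation should occur at the pyranone carbonyl oxygen, the only oxygen whose alkylation gives an aromatic cation, and give the 1-methoxy pyrylium triflate F2. NaBH4 at −78 °C should reduce the cationic C1 of F2 far faster than the neutral ketone and give the 1-methoxy acetal F3. F3 under the conditions of step 14 (Et3SiH, BF3·OEt2) ionises to the same cation 21 and is reduced to 22.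

Step 7. The most likely failure is poor enantiofacial discrimination together with slow oxygen transfer, since the peroxide is di-ortho-substituted and electron-rich; it may decompose or acylate the catalyst nitrogen before the enamine attacks, and the product aldehyde may be deformylated. Fallback (carboxylate as nucleophile plus enzymatic desymmetrisation, from 4 back to 10): acid 4 is alkylated at oxygen with dimethyl 2-bromo-2-methylmalonate (CsHCO3, DMF, rt), where the hindered acid reacts through its unhindered oxygen, to give the achiral malonate F4. A hydrolase (pig liver esterase, pH 7 buffer) selected for the required sense cleaves one enantiotopic ester to the half-ester F5. BH3·SMe2 reduces the acid selectively to the hydroxy ester F6, and Dess–Martin periodinane oxidises F6 to 10. This fallback also avoids the peroxy compounds 5 and 6.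

Step 8. The most likely failure is poor diastereofacial selectivity, if the zinc chelate between the aldehyde and the ester does not control the addition or if attack passes the aroyloxy group. Fallback (catalyst control in place of substrate control, from 10 back to 12): propargylation with allenylboronic acid pinacol ester under a chiral BINOL-derived phosphoric acid (3,3′-bis(2,4,6-triisopropylphenyl) type, enantiomer chosen for the 6R sense; toluene, 4 Å sieves, −20 °C). The closed six-membered boron transition state transfers the propargyl group without reliance on chelation. No new compound is involved.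

Step 11. The most likely failure is acylation of the β-keto ester enol by the acid chloride, or deconjugation of the crotonyl unit through a vinylketene under amine base; either would consume 15 or give the wrong acyl group. Fallback (alkynyl addition to an aldehyde and late oxidation, from 13 back to 17): 13 is deprotonated at the alkyne terminus (LiN(iPr)2, THF, −78 °C) and added to (E)-crotonaldehyde to give the propargylic alcohol F7 as a carbinol mixture. Claisen condensation of F7 with the lithium enolate of methyl acetate (5 equiv) gives the hydroxy β-keto ester F8. MnO2 (CH2Cl2) oxidises the doubly activated alcohol of F8 to 17.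

## Further compounds

F1 | step 12 | methyl (4R,5R,7E,10E)-5-(tert-butyldimethylsilyloxy)-4-methyl-4-{[2-methoxy-6-methyl-4-(triisopropylsilyloxy)benzoyl]oxy}-3,9-dioxo-7-(pyrrolidin-1-yl)dodeca-7,10-dienoate | C/C=C/C(=O)/C=C(/N1CCCC1)C[C@@H](O[Si](C)(C)C(C)(C)C)[C@@](C)(OC(=O)c1c(C)cc(O[Si](C(C)C)(C(C)C)C(C)C)cc1OC)C(=O)CC(=O)OC
F2 | step 13 | (6R,7R)-6-(tert-butyldimethylsilyloxy)-1-methoxy-7-methyl-7-{[2-methoxy-6-methyl-4-(triisopropylsilyloxy)benzoyl]oxy}-8-oxo-3-[(E)-prop-1-enyl]-5,6,7,8-tetrahydroisochromenylium triflate | C/C=C/c1cc2c(c(OC)[o+]1)C(=O)[C@](C)(OC(=O)c3c(C)cc(O[Si](C(C)C)(C(C)C)C(C)C)cc3OC)[C@H](O[Si](C)(C)C(C)(C)C)C2.[O-]S(=O)(=O)C(F)(F)F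
F3 | step 13 | (6R,7R)-6-(tert-butyldimethylsilyloxy)-1-methoxy-7-methyl-8-oxo-3-[(E)-prop-1-enyl]-5,6,7,8-tetrahydro-1H-isochromen-7-yl 2-methoxy-6-methyl-4-(triisopropylsilyloxy)benzoate (C1 epimers) | C/C=C/C1=CC2=C(C(OC)O1)C(=O)[C@](C)(OC(=O)c3c(C)cc(O[Si](C(C)C)(C(C)C)C(C)C)cc3OC)[C@H](O[Si](C)(C)C(C)(C)C)C2
F4 | step 7 | dimethyl 2-methyl-2-{[2-methoxy-6-methyl-4-(triisopropylsilyloxy)benzoyl]oxy}propanedioate | COC(=O)C(C)(OC(=O)c1c(C)cc(O[Si](C(C)C)(C(C)C)C(C)C)cc1OC)C(=O)OC
F5 | step 7 | (2R)-3-methoxy-2-methyl-2-{[2-methoxy-6-methyl-4-(triisopropylsilyloxy)benzoyl]oxy}-3-oxopropanoic acid | COC(=O)[C@](C)(OC(=O)c1c(C)cc(O[Si](C(C)C)(C(C)C)C(C)C)cc1OC)C(=O)O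
F6 | step 7 | methyl (2R)-3-hydroxy-2-methyl-2-{[2-methoxy-6-methyl-4-(triisopropylsilyloxy)benzoyl]oxy}propanoate | COC(=O)[C@](C)(OC(=O)c1c(C)cc(O[Si](C(C)C)(C(C)C)C(C)C)cc1OC)CO
F0 | step 8 | none | none
F7 | step 11 | methyl (2R,3R,8E)-3-(tert-butyldimethylsilyloxy)-7-hydroxy-2-methyl-2-{[2-methoxy-6-methyl-4-(triisopropylsilyloxy)benzoyl]oxy}dec-8-en-5-ynoate (C7 epimers) | COC(=O)[C@](C)(OC(=O)c1c(C)cc(O[Si](C(C)C)(C(C)C)C(C)C)cc1OC)[C@H](O[Si](C)(C)C(C)(C)C)CC#CC(O)/C=C/C
F8 | step 11 | methyl (4R,5R,10E)-5-(tert-butyldimethylsilyloxy)-9-hydroxy-4-methyl-4-{[2-methoxy-6-methyl-4-(triisopropylsilyloxy)benzoyl]oxy}-3-oxododec-10-en-7-ynoate (C9 epimers) | COC(=O)CC(=O)[C@](C)(OC(=O)c1c(C)cc(O[Si](C(C)C)(C(C)C)C(C)C)cc1OC)[C@H](O[Si](C)(C)C(C)(C)C)CC#CC(O)/C=C/C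
A1 | alternative 1 | (6R,7R)-6-(tert-butyldimethylsilyloxy)-7-hydroxy-7-methyl-3-[(E)-prop-1-enyl]-6,7-dihydro-1H-isochromen-8(5H)-one | C/C=C/C1=CC2=C(CO1)C(=O)[C@](C)(O)[C@H](O[Si](C)(C)C(C)(C)C)C2
A2 | alternative 1 | 4-[(2R)-2-(tert-butyldimethylsilyloxy)-3-oxobutyl]-6-[(E)-prop-1-enyl]-2H-pyran-3-carbaldehyde | C/C=C/C1=CC(C[C@@H](O[Si](C)(C)C(C)(C)C)C(C)=O)=C(C=O)CO1
A3 | alternative 2 | methyl (4R,5R)-2,4-dihydroxy-5-methyl-5-{[2-methoxy-6-methyl-4-(triisopropylsilyloxy)benzoyl]oxy}-6-oxocyclohex-1-ene-1-carboxylate | COC(=O)C1=C(O)C[C@@H](O)[C@@](C)(OC(=O)c2c(C)cc(O[Si](C(C)C)(C(C)C)C(C)C)cc2OC)C1=O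
A4 | alternative 2 | methyl acetoacetate | CC(=O)CC(=O)OC
A5 | alternative 3 | (6R,7R)-6-(tert-butyldimethylsilyloxy)-7-methyl-8-oxo-3-[(E)-prop-1-enyl]-5,6,7,8-tetrahydro-1H-isochromen-7-yl but-2-ynoate | C/C=C/C1=CC2=C(CO1)C(=O)[C@](C)(OC(=O)C#CC)[C@H](O[Si](C)(C)C(C)(C)C)C2
A6 | alternative 3 | 1,1-dimethoxy-3-(trimethylsilyloxy)buta-1,3-diene | C=C(O[Si](C)(C)C)C=C(OC)OC
A7 | alternative 3 | (6R,7R)-6-(tert-butyldimethylsilyloxy)-7-methyl-8-oxo-3-[(E)-prop-1-enyl]-5,6,7,8-tetrahydro-1H-isochromen-7-yl 4-hydroxy-2-methoxy-6-methylbenzoate | C/C=C/C1=CC2=C(CO1)C(=O)[C@](C)(OC(=O)c3c(C)cc(O)cc3OC)[C@H](O[Si](C)(C)C(C)(C)C)C2
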